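**Assumption:** the SMILES encodes the natural (2S)-flavanone (checked by CIP: O1 > C1′ > C3 > H). Compounds 1, 2, 4, 7, 9 and the ligand (R)-t-BuPyOx are taken as catalogue chemicals. The route is designed from known reaction classes and has not been run.

## Retrosynthetic overview

1. Target 11 ⇒ silyl ether 10 (desilylation) ⇒ chromone 8 + arylboronic acid 9, by enantioselective Pd-catalysed conjugate addition. C2 is set last, so nothing basic follows it.
2. Prenyl of 8 ⇒ 6-allyl chromone 6 (cross-metathesis) ⇒ 5-O-allyl chromone 5 (aromatic Claisen). C6 is the only open ortho position, which fixes the regiochemistry.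
3. Chromone 5 ⇒ mono-allyl ether 3 (enaminone cyclisation through the only free phenol) ⇒ symmetric acetophenone 1.
4. Ring order: rings A and B are purchased; the pyranone ring is closed in step 2; the C2 stereocentre is created in step 5.

## Route

**Step 1**
Reactants: 1, 1-(2,6-dihydroxy-4-methoxyphenyl)ethan-1-one; 2, allyl bromide
Product: 3, 1-[2-(allyloxy)-6-hydroxy-4-methoxyphenyl]ethan-1-one
Conditions: allyl bromide (1.1 equiv), K2CO3 (1.5 equiv), acetone, reflux
Reagents that add atoms: allyl bromide, C=CCBr
Why: Williamson ether synthesis; the two OH groups of 1 are symmetry-equivalent, so only one mono-ether can form, and the remaining OH is strongly H-bonded to the ketone and resists a second alkylation.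

**Step 2**
Reactants: 3; 4, N,N-dimethylformamide dimethyl acetal (DMF-DMA)
Product: 5, 5-(allyloxy)-7-methoxy-4H-chromen-4-one
Conditions: DMF-DMA (2 equiv), toluene, 100 °C; then conc. HCl, CH2Cl2, rt (one pot)
Reagents that add atoms: DMF-DMA, COC(OC)N(C)C (supplies C2–H of the chromone)
Why: enaminone formation followed by acid cyclodehydration (chromone synthesis); only one phenol is free, so the position of the ring oxygen is unambiguous, and the allyl ether is acid-stable.

**Step 3**
Reactants: 5
Product: 6, 6-allyl-5-hydroxy-7-methoxy-4H-chromen-4-one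
Conditions: Eu(fod)3 (10 mol %), PhCl, 120 °C
Reagents that add atoms: none
Why: aromatic Claisen rearrangement accelerated by Eu(III) chelation to C4=O/5-O; C6 is the only ortho position bearing H (C4a is blocked), and the unsubstituted allyl dienone re-aromatises at C6 rather than Cope-migrating to C8.

**Step 4**
Reactants: 6; 7, 2-methyl-2-butene
Product: 8, 5-hydroxy-7-methoxy-6-(3-methylbut-2-en-1-yl)-4H-chromen-4-one
Conditions: Grubbs II (5 mol %), 2-methyl-2-butene/CH2Cl2, 40 °C, sealed tube
Reagents that add atoms: 2-methyl-2-butene, CC=C(C)C (supplies the =CMe2 terminus; propene is lost)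
Why: olefin cross-metathesis of a terminal alkene with excess trisubstituted alkene converts allyl to prenyl; the electron-poor chromone C2=C3 and the free chelated phenol are inert.

**Step 5**
Reactants: 8; 9, [4-(tert-butyldimethylsilyloxy)phenyl]boronic acid
Product: 10, (2S)-2-[4-(tert-butyldimethylsilyloxy)phenyl]-5-hydroxy-7-methoxy-6-(3-methylbut-2-en-1-yl)chroman-4-one
Conditions: Pd(OCOCF3)2 (5 mol %), (R)-t-BuPyOx (6 mol %), NH4PF6 (30 mol %), H2O (5 equiv), ClCH2CH2Cl, 60 °C
Reagents that add atoms: boronic acid 9, CC(C)(C)[Si](C)(C)Oc1ccc(B(O)O)cc1 (aryl group; the C3 hydrogen comes from water)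
Why: Pd(II)/pyridine-oxazoline catalysed enantioselective conjugate addition of an arylboronic acid to the chromone; the ligand controls which face of C2=C3 receives the aryl, and the (R)-ligand is chosen by analogy with the (S)-ligand → (R)-product model to give 2S. The non-basic medium prevents retro-oxa-Michael racemisation, and the trisubstituted prenyl alkene is a poor partner for Ar–Pd insertion.

**Step 6**
Reactants: 10
Product: 11, (2S)-5-hydroxy-2-(4-hydroxyphenyl)-7-methoxy-6-(3-methylbut-2-en-1-yl)chroman-4-one
Conditions: HF·pyridine, THF/pyridine, 0 °C → rt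
Reagents that add atoms: none
Why: fluoride cleavage of the aryl silyl ether under mildly acidic conditions; no phenoxide is formed, so C2 is not scrambled by ring-opening, and the conditions are too mild to cyclise the prenyl group onto the 5-OH.

## Compound list

1 | 1-(2,6-dihydroxy-4-methoxyphenyl)ethan-1-one | CC(=O)c1c(O)cc(OC)cc1O | starting material
2 | allyl bromide | C=CCBr | starting material
3 | 1-[2-(allyloxy)-6-hydroxy-4-methoxyphenyl]ethan-1-one | CC(=O)c1c(O)cc(OC)cc1OCC=C | intermediate
4 | DMF dimethyl acetal | COC(OC)N(C)C | starting material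
5 | 5-(allyloxy)-7-methoxy-4H-chromen-4-one | O=c1ccoc2cc(OC)cc(OCC=C)c12 | intermediate
6 | 6-allyl-5-hydroxy-7-methoxy-4H-chromen-4-one | O=c1ccoc2cc(OC)c(CC=C)c(O)c12 | intermediate
7 | 2-methyl-2-butene | CC=C(C)C | starting material
8 | 5-hydroxy-7-methoxy-6-(3-methylbut-2-en-1-yl)-4H-chromen-4-one | O=c1ccoc2cc(OC)c(CC=C(C)C)c(O)c12 | intermediate
9 | [4-(tert-butyldimethylsilyloxy)phenyl]boronic acid | CC(C)(C)[Si](C)(C)Oc1ccc(B(O)O)cc1 | starting material
10 | (2S)-2-[4-(TBSO)phenyl]-5-hydroxy-7-methoxy-6-prenylchroman-4-one | COc1cc2c(c(O)c1CC=C(C)C)C(=O)C[C@@H](c1ccc(O[Si](C)(C)C(C)(C)C)cc1)O2 | intermediate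
11 | (2S)-5-hydroxy-2-(4-hydroxyphenyl)-7-methoxy-6-(3-methylbut-2-en-1-yl)chroman-4-one | COc1cc2c(c(O)c1CC=C(C)C)C(=O)C[C@@H](c1ccc(O)cc1)O2 | target

## Summary

Total steps: 6. Longest linear sequence: 6 (fully linear; 2, 4, 7 and 9 are purchased).

Steps most likely to fail:

1. **Step 5 (asymmetric arylation).** The chelating 5-OH may sequester Pd, the electron-rich chromone may react slowly, and the sense of induction rests on analogy. Check the product by CD; (2S)-flavanones show a negative Cotton effect near 290 nm. Fallback: set C2 before the prenyl chemistry. Take (2S)-sakuranetin (chiral pool) as its 4′-O-TBS ether, 5-O-allylate under Mitsunobu conditions, then run the same Eu(fod)3 Claisen, cross-metathesis and desilylation on the flavanone.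

2. **Step 3 (Claisen).** Risks are a sluggish rearrangement, some C8 product, or dihydrofuran formation at high temperature. Fallback: drop the sigmatropic approach. Iodinate 5-hydroxy-7-methoxychromone at C6 (BnMe3N·ICl2, CaCO3), then install prenyl directly by Pd-catalysed cross-coupling with prenyl-Bpin or prenyl-SnBu3 to reach 8.

3. **Step 4 (cross-metathesis).** Ru–H isomerisation of the allyl group to the conjugated propenyl arene, or incomplete conversion, is possible. Fallback: avoid metathesis. Make the 5-O-(1,1-dimethylallyl) ether of 5-hydroxy-7-methoxychromone (Pd(PPh3)4, tert-butyl 2-methylbut-3-en-2-yl carbonate) and let its ortho-Claisen rearrangement deliver the prenyl group at C6 in one step.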